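# Hierochin B (19) by aryne etherification and C7 oxygenation of a syn-aldol-derived fluoroarene

## The problem

Hierochin B (19) is a 2-aryl-3-hydroxymethyl-2,3-dihydrobenzofuran. Ring A (benzo) is fused to ring B (dihydrofuran), ring C (3,4-dimethoxyphenyl) sits on C2, a hydroxymethyl group on C3, a methoxy group on C7 and an (E)-3-hydroxyprop-1-enyl chain on C5. The only stereocentres are C2 (S) and C3 (R). They are adjacent and trans, so the relative configuration is the favoured one, but the absolute configuration must be imposed. This is done most economically when the C2–C3 bond is formed, so that one reagent-controlled event sets both centres. Three functions are fragile: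

- the allylic alcohol of the side chain, which does not tolerate acid, oxidants, strong base or hydrogenation;
- the O1–C2 bond, a para-alkoxybenzylic ether that opens or epimerizes once acid ionizes C2;
- the C3–H bond, benzylic with O1 in the β-position, through which a strong base can open ring B by elimination.

Ring A is tetrasubstituted (C3a, C5, C7, C7a), and arenes that already carry this pattern with a usable handle at each position are not readily bought. The decisive feature is that the ring oxygen O1 and the methoxy oxygen stand on neighbouring carbons, C7a and C7. These are the two carbons of an aryne. The oxygen on C2 is held three atoms (C2, C3, C3a) from C7a, so it can add only there and leave a carbanion at C7 for an oxygen electrophile.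

## Retrosynthesis

**Side chain (19 ⇒ 18 ⇒ 16 + 17).** The two silyl ethers of 18 are removed last, and the C5–vinyl bond is cut to aryl chloride 16 and the purchasable (E)-alkenyl boronate 17. The allylic alcohol could not pass through the organolithium chemistry needed earlier, whereas a chloride can. The neighbouring cut, a C5 aldehyde followed by olefination and reduction, costs two steps and would require a masked aldehyde to survive a lithium amide. The boronate delivers the three carbons, the E geometry and the oxygen in one coupling. The forward reaction must insert palladium into an electron-rich aryl chloride.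

**Methyl ether (16 ⇒ 15).** The O–CH3 bond at C7 is cut to phenol 15. The oxygen is accepted as a phenol because borylation and oxidation is the dependable way to turn an aryllithium into a C–O bond. The forward step is a routine phenol methylation.

**Ring B and the C7 oxygen (15 ⇒ 10).** The O1–C7a and C7–O bonds are cut together. This leads to fluoro alcohol 10, whose ring A carries only fluorine (at the future C7a) and chlorine (at the future C5). The neighbouring cut of O1–C2, closing a phenol onto an activated benzylic carbon, would need ring A to arrive with both oxygens and the halogen in place and would put the C2 configuration at risk through ionization. The aryne cut starts from a bought disubstituted arylacetic acid and touches neither stereocentre. The forward reaction asks four things: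

- the base must remove the one hydrogen ortho to fluorine;
- the tethered alkoxide must add to C7a;
- the C7 aryllithium must last until a borate ester is added;
- the silyl group on the primary oxygen must stay in place, because that oxygen is also three atoms from C7a. For this reason a triisopropylsilyl ether is used.

**Protecting group and auxiliary (10 ⇒ 9 ⇒ 8).** The Si–O bond is cut to diol 9, and the primary alcohol is traced to the acyl carbon of aldol adduct 8. Reductive removal of the auxiliary gives the diol directly at the right oxidation state. The bulky silyl chloride then has only to tell a primary from a secondary benzylic hydroxyl.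

**Stereocentres (8 ⇒ 4 + 5; 4 ⇒ 1 + 2).** The C2–C3 bond (benzofuran numbering) is cut by an auxiliary-controlled syn aldol between imide 4 and aldehyde 5. This is the only step that creates stereocentres and it sets both at once. The syn adduct maps onto the trans ring, because the hydroxyl and the fluoroaryl group become ring members. Imide 4 comes from acid 1 and oxazolidinone 2. All four building blocks (1, 2, 5, 17) are commercial.

## Roads not taken

**Alternative 1: sulfur ylide [4+1] annulation onto an ortho-quinone methide.**
- Cut: C2–C3 and O1–C2.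
- Forward key step: Cs2CO3 expels sulfinate from sulfonyl phenol A2. The 3,4-dimethoxybenzyl ylide from the C2-symmetric thiolanium salt A3 adds to the methide carbon, and the phenoxide displaces the sulfide to give A1. A3 is used as one antipode; which antipode leads to the (2S,3R) series would have to be established.
- Merits: it joins the two aryl halves, closes ring B and sets both stereocentres in one step. The trans relationship follows from the anti-periplanar closure of the betaine. The methoxy group and a bromide are present from the start, so A1 is only a coupling with 17 and a desilylation away from 19.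
- Weak points:
  - The quinone methide has an alkyl-type substituent (CH2OSi) with hydrogens next to the methide carbon. Such species tautomerize to vinylphenols and oligomerize far more readily than the aryl-substituted ones on which this annulation is established.
  - The ylide is an electron-rich benzyl ylide and is not carbonyl-stabilized. It needs a stronger base than is ideal for slow release of the quinone methide.
  - Absolute control rests on a stoichiometric chiral sulfide whose sense and level of induction with this acceptor are unknown.
- Comparison: this road is shorter (about five steps against eight), more convergent, and avoids both the late methylation and the sluggish aryl chloride. Against that, the chosen plan draws its stereocentres from an aldol of predictable sense, and its key step creates no stereocentre and has no regiochemical choice.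

**Alternative 2: oxidative ring contraction of an (S)-flavanone.**
- Cut: C3–C3a, formed by a 1,2-shift of ring A.
- Forward key step: chalcone A6 is cyclized enantioselectively to flavanone A5. PhI(OAc)2 and H2SO4 in HC(OMe)3 then make ring A migrate from the carbonyl carbon to the α-carbon, and the old carbonyl carbon emerges as the methyl ester of A4.
- Merits: A5 comes from simple aldol-condensation chemistry, and the ring A oxygen pattern is in place from the start. The contraction is a known reaction of flavanones and gives the trans ester. C3 stays correctable, since it is α to an ester and trans is favoured.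
- Weak points:
  - Flavanones racemize by reversible ring opening to the chalcone (here A6), and a hot acidic medium invites exactly this.
  - The electron-rich ring C at C2 is a better migrating group than the bromine-deactivated ring A, so the shift towards an isoflavone skeleton and dehydrogenation to a flavone compete.
  - The iodine oxidant can attack ring C.
  - The ester must be reduced afterwards, which brings the count to about seven steps.
- Comparison: the length is similar, and this road needs no organolithium step and no late methylation. The chosen plan offers a route without a racemizable intermediate and a key step whose selectivity is fixed by structure, not by migratory aptitude.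

**Alternative 3: asymmetric Prins hydroxymethylation with phenol capture.**
- Cut: the bond from C3 to the hydroxymethyl carbon, and O1–C2.
- Forward key step: stilbene A8 and formaldehyde A9 react under a confined chiral imidodiphosphorimidate acid. The activated formaldehyde attacks the alkene carbon next to ring A, the C2 cation stabilized by ring C is captured by the phenol, and A7 results. Its aldehyde is then homologated to the propenol.
- Merits: it is the shortest route (about five or six steps), catalytic in the chiral element, and free of protecting groups and auxiliaries.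
- Weak points:
  - Plain acid-catalysed addition of the phenol to the protonated alkene closes ring B without the one-carbon unit.
  - Formaldehyde and acid can hydroxymethylate the electron-rich rings, and a second formaldehyde can intercept the cation before the phenol, which is made less nucleophilic by the para formyl group.
  - The regiochemistry depends on ring C stabilizing the cation better than the ortho-hydroxylated ring A.
  - Enantiocontrol by such acids is established for simple styrenes, not for a 1,2-diaryl alkene with five Lewis-basic oxygens.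
- Comparison: in step count and atom economy this road is clearly better. The chosen plan sets against it that every regiochemical and stereochemical outcome is fixed by well-understood elements (auxiliary, a single ortho hydrogen, tether length). Its risk is confined to one trapping event instead of a catalyst–substrate match that decides both stereocentres.

Key step: step 5

Assumption: fluorine outranks chlorine as ortho director towards lithium amide bases in 10, as in simple chlorofluoroarenes, and the boron aldol of arylacetyl imide 4 follows the normal syn sense of propionyl imides.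

## Route

Step 1
Reactants: 1 2-(5-chloro-2-fluorophenyl)acetic acid; 2 (S)-4-benzyl-2-oxazolidinone
Product: 4 (S)-4-benzyl-3-[2-(5-chloro-2-fluorophenyl)acetyl]oxazolidin-2-one, via mixed pivalic anhydride 3 (not isolated)
Conditions: PivCl, Et3N, THF, −20 °C; then 2, LiCl, −20 °C → rt
Reagents that add atoms: none
Why: N-acylation of an oxazolidinone through a mixed pivalic anhydride, with LiCl and Et3N activating the auxiliary so that no prior lithiation is needed; attack should go to the less hindered arylacetyl carbonyl of 3.

Step 2
Reactants: 4 (S)-4-benzyl-3-[2-(5-chloro-2-fluorophenyl)acetyl]oxazolidin-2-one; 5 3,4-dimethoxybenzaldehyde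
Product: 8 (S)-4-benzyl-3-[(2S,3S)-2-(5-chloro-2-fluorophenyl)-3-(3,4-dimethoxyphenyl)-3-hydroxypropanoyl]oxazolidin-2-one, via Z dibutylboron enolate 6 (not isolated), via dibutylboron aldolate 7 (not isolated)
Conditions: Bu2BOTf, i-Pr2NEt, CH2Cl2, −78 → 0 °C; 5, −78 → 0 °C; pH 7 buffer, MeOH, 30% H2O2, 0 °C
Reagents that add atoms: none
Why: Evans syn aldol reaction: soft enolization should give Z enolate 6, which reacts through a Zimmerman–Traxler chair with the auxiliary carbonyl turned away and the aldehyde on the enolate face opposite the benzyl group; this sets both stereocentres (2S,3S, syn), which become C3 (R) and C2 (S) of the benzofuran.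

Step 3
Reactants: 8 (S)-4-benzyl-3-[(2S,3S)-2-(5-chloro-2-fluorophenyl)-3-(3,4-dimethoxyphenyl)-3-hydroxypropanoyl]oxazolidin-2-one
Product: 9 (1S,2R)-2-(5-chloro-2-fluorophenyl)-1-(3,4-dimethoxyphenyl)propane-1,3-diol
Conditions: LiBH4, MeOH (1 equiv), THF, 0 °C
Reagents that add atoms: none
Why: Reductive cleavage of an N-acyl oxazolidinone by LiBH4 at the exocyclic carbonyl should release the primary alcohol and auxiliary 2 without touching either stereocentre; low temperature and short contact keep retro-aldol cleavage down.

Step 4
Reactants: 9 (1S,2R)-2-(5-chloro-2-fluorophenyl)-1-(3,4-dimethoxyphenyl)propane-1,3-diol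
Product: 10 (1S,2R)-2-(5-chloro-2-fluorophenyl)-1-(3,4-dimethoxyphenyl)-3-(triisopropylsilyloxy)propan-1-ol
Conditions: TIPSCl, imidazole, DMAP (cat.), CH2Cl2, 0 °C → rt
Reagents that add atoms: triisopropylsilyl chloride, CC(C)[Si](Cl)(C(C)C)C(C)C
Why: Selective silylation of a primary over a secondary benzylic hydroxyl by a bulky silyl chloride; the triisopropylsilyl ether is chosen because it is the common silyl ether least prone to oxygen-to-oxygen migration under the alkoxide of step 5.

Step 5
Reactants: 10 (1S,2R)-2-(5-chloro-2-fluorophenyl)-1-(3,4-dimethoxyphenyl)-3-(triisopropylsilyloxy)propan-1-ol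
Product: 15 (2S,3R)-5-chloro-2-(3,4-dimethoxyphenyl)-3-[(triisopropylsilyloxy)methyl]-2,3-dihydrobenzofuran-7-ol, via ortho-lithiated lithium alkoxide 11 (not isolated), via aryne lithium alkoxide 12 (not isolated), via 7-lithio-2,3-dihydrobenzofuran 13 (not isolated), via lithium aryltrimethoxyborate 14 (not isolated)
Conditions: n-BuLi (1.0 equiv), THF, −78 °C; lithium 2,2,6,6-tetramethylpiperidide (1.2 equiv, from 2,2,6,6-tetramethylpiperidine and n-BuLi), −78 °C, then −78 → −30 °C; B(OMe)3, −78 °C → rt; AcOH, 30% H2O2, 0 °C → rt
Reagents that add atoms: hydrogen peroxide, OO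
Why: n-BuLi takes the hydroxyl proton and the lithium amide then removes the only hydrogen ortho to fluorine (the future C7), giving 11. On warming, 11 loses LiF to give aryne 12 with the strained bond between C7 and C7a. The lithium alkoxide, held three atoms from C7a, adds in the ring plane to that carbon in a 5-exo-dig closure of ring B, forming O1–C7a and leaving aryllithium 13 at C7 beside the new ether oxygen. B(OMe)3, added only after the cyclization so that it cannot intercept 11, converts 13 into borate 14, and peroxide oxidation with 1,2-migration of the aryl group from boron to oxygen gives phenol 15. The closest known reaction types are base-induced aryne formation from haloarenes with capture by a tethered alkoxide to give dihydrobenzofurans and chromans, electrophilic trapping of the aryllithium left by nucleophile addition to an aryne, and borylation–oxidation of aryllithiums. No stereocentre is formed: C2 and C3 come unchanged from the aldol, so the syn arrangement of 10 appears as the trans ring. The step needs regiocontrol at both aryne carbons, which the substrate secures through the single hydrogen ortho to fluorine and the tether length, and it needs the other oxygen to stay silylated, which the triisopropylsilyl group secures.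

Step 6
Reactants: 15 (2S,3R)-5-chloro-2-(3,4-dimethoxyphenyl)-3-[(triisopropylsilyloxy)methyl]-2,3-dihydrobenzofuran-7-ol
Product: 16 (2S,3R)-5-chloro-2-(3,4-dimethoxyphenyl)-7-methoxy-3-[(triisopropylsilyloxy)methyl]-2,3-dihydrobenzofuran
Conditions: MeI, K2CO3, DMF, rt
Reagents that add atoms: iodomethane, CI
Why: Williamson O-methylation of the only acidic hydroxyl; carbonate is too weak to touch C3–H or the silyl ether.

Step 7
Reactants: 16 (2S,3R)-5-chloro-2-(3,4-dimethoxyphenyl)-7-methoxy-3-[(triisopropylsilyloxy)methyl]-2,3-dihydrobenzofuran; 17 (E)-3-(tert-butyldimethylsilyloxy)prop-1-enylboronic acid pinacol ester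
Product: 18 (2S,3R)-5-[(E)-3-(tert-butyldimethylsilyloxy)prop-1-enyl]-2-(3,4-dimethoxyphenyl)-7-methoxy-3-[(triisopropylsilyloxy)methyl]-2,3-dihydrobenzofuran
Conditions: Pd(OAc)2 (cat.), SPhos, K3PO4, toluene/H2O, 90 °C
Reagents that add atoms: none
Why: Suzuki–Miyaura coupling; the SPhos-ligated zerovalent palladium formed in the flask inserts into electron-rich aryl chlorides, and alkenyl boronates transfer with retention of the E geometry.

Step 8
Reactants: 18 (2S,3R)-5-[(E)-3-(tert-butyldimethylsilyloxy)prop-1-enyl]-2-(3,4-dimethoxyphenyl)-7-methoxy-3-[(triisopropylsilyloxy)methyl]-2,3-dihydrobenzofuran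
Product: 19 hierochin B, (E)-3-[(2S,3R)-2-(3,4-dimethoxyphenyl)-3-(hydroxymethyl)-7-methoxy-2,3-dihydrobenzofuran-5-yl]prop-2-en-1-ol
Conditions: Bu4NF, THF, 0 °C → rt
Reagents that add atoms: none
Why: Fluoride-mediated cleavage of both silyl ethers under conditions that leave the allylic alcohol, the benzylic ether and both stereocentres alone.

## Compound list

1 | 2-(5-chloro-2-fluorophenyl)acetic acid | OC(=O)Cc1cc(Cl)ccc1F | starting material
2 | (S)-4-benzyl-2-oxazolidinone | O=C1N[C@@H](Cc2ccccc2)CO1 | starting material
3 | 2-(5-chloro-2-fluorophenyl)acetic pivalic anhydride | CC(C)(C)C(=O)OC(=O)Cc1cc(Cl)ccc1F | intermediate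
4 | (S)-4-benzyl-3-[2-(5-chloro-2-fluorophenyl)acetyl]oxazolidin-2-one | O=C(Cc1cc(Cl)ccc1F)N1[C@@H](Cc2ccccc2)COC1=O | intermediate
5 | 3,4-dimethoxybenzaldehyde | COc1ccc(C=O)cc1OC | starting material
6 | (S)-4-benzyl-3-[(Z)-2-(5-chloro-2-fluorophenyl)-1-(dibutylboryloxy)ethenyl]oxazolidin-2-one | CCCCB(CCCC)O/C(=C\c1cc(Cl)ccc1F)N1[C@@H](Cc2ccccc2)COC1=O | intermediate
7 | (S)-4-benzyl-3-[(2S,3S)-2-(5-chloro-2-fluorophenyl)-3-(dibutylboryloxy)-3-(3,4-dimethoxyphenyl)propanoyl]oxazolidin-2-one | COc1ccc([C@@H](OB(CCCC)CCCC)[C@@H](C(=O)N3[C@@H](Cc4ccccc4)COC3=O)c2cc(Cl)ccc2F)cc1OC | intermediate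
8 | (S)-4-benzyl-3-[(2S,3S)-2-(5-chloro-2-fluorophenyl)-3-(3,4-dimethoxyphenyl)-3-hydroxypropanoyl]oxazolidin-2-one | COc1ccc([C@@H](O)[C@@H](C(=O)N3[C@@H](Cc4ccccc4)COC3=O)c2cc(Cl)ccc2F)cc1OC | intermediate
9 | (1S,2R)-2-(5-chloro-2-fluorophenyl)-1-(3,4-dimethoxyphenyl)propane-1,3-diol | COc1ccc([C@@H](O)[C@@H](CO)c2cc(Cl)ccc2F)cc1OC | intermediate
10 | (1S,2R)-2-(5-chloro-2-fluorophenyl)-1-(3,4-dimethoxyphenyl)-3-(triisopropylsilyloxy)propan-1-ol | COc1ccc([C@@H](O)[C@@H](CO[Si](C(C)C)(C(C)C)C(C)C)c2cc(Cl)ccc2F)cc1OC | intermediate
11 | lithium (1S,2R)-2-(5-chloro-2-fluoro-3-lithiophenyl)-1-(3,4-dimethoxyphenyl)-3-(triisopropylsilyloxy)propan-1-olate | COc1ccc([C@@H](O[Li])[C@@H](CO[Si](C(C)C)(C(C)C)C(C)C)c2cc(Cl)cc([Li])c2F)cc1OC | intermediate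
12 | lithium (1S,2R)-2-(5-chloro-2,3-didehydrophenyl)-1-(3,4-dimethoxyphenyl)-3-(triisopropylsilyloxy)propan-1-olate (aryne) | COc1ccc([C@@H](O[Li])[C@@H](CO[Si](C(C)C)(C(C)C)C(C)C)C2=CC(Cl)=CC#C2)cc1OC | intermediate
13 | [(2S,3R)-5-chloro-2-(3,4-dimethoxyphenyl)-3-[(triisopropylsilyloxy)methyl]-2,3-dihydrobenzofuran-7-yl]lithium | COc1ccc([C@H]2Oc3c([Li])cc(Cl)cc3[C@@H]2CO[Si](C(C)C)(C(C)C)C(C)C)cc1OC | intermediate
14 | lithium [(2S,3R)-5-chloro-2-(3,4-dimethoxyphenyl)-3-[(triisopropylsilyloxy)methyl]-2,3-dihydrobenzofuran-7-yl]trimethoxyborate | COc1ccc([C@H]2Oc3c([B-](OC)(OC)OC)cc(Cl)cc3[C@@H]2CO[Si](C(C)C)(C(C)C)C(C)C)cc1OC.[Li+] | intermediate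
15 | (2S,3R)-5-chloro-2-(3,4-dimethoxyphenyl)-3-[(triisopropylsilyloxy)methyl]-2,3-dihydrobenzofuran-7-ol | COc1ccc([C@H]2Oc3c(O)cc(Cl)cc3[C@@H]2CO[Si](C(C)C)(C(C)C)C(C)C)cc1OC | intermediate
16 | (2S,3R)-5-chloro-2-(3,4-dimethoxyphenyl)-7-methoxy-3-[(triisopropylsilyloxy)methyl]-2,3-dihydrobenzofuran | COc1ccc([C@H]2Oc3c(OC)cc(Cl)cc3[C@@H]2CO[Si](C(C)C)(C(C)C)C(C)C)cc1OC | intermediate
17 | (E)-3-(tert-butyldimethylsilyloxy)prop-1-enylboronic acid pinacol ester | CC1(C)OB(/C=C/CO[Si](C)(C)C(C)(C)C)OC1(C)C | starting material
18 | (2S,3R)-5-[(E)-3-(tert-butyldimethylsilyloxy)prop-1-enyl]-2-(3,4-dimethoxyphenyl)-7-methoxy-3-[(triisopropylsilyloxy)methyl]-2,3-dihydrobenzofuran | COc1ccc([C@H]2Oc3c(OC)cc(/C=C/CO[Si](C)(C)C(C)(C)C)cc3[C@@H]2CO[Si](C(C)C)(C(C)C)C(C)C)cc1OC | intermediate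
19 | hierochin B, (E)-3-[(2S,3R)-2-(3,4-dimethoxyphenyl)-3-(hydroxymethyl)-7-methoxy-2,3-dihydrobenzofuran-5-yl]prop-2-en-1-ol | COc1ccc([C@H]2Oc3c(OC)cc(/C=C/CO)cc3[C@@H]2CO)cc1OC | target

## Step count and least certain steps

Total steps: 8. Longest linear sequence: 8 (1 → 19).

**Step 5 (key step).**
- What may go wrong:
  - Protonation of aryllithium 13 by the tetramethylpiperidine released in the lithiation is the most likely failure. A carbanion next to an ether oxygen is more basic than the hindered amide, so ring B would close but C7 would end as C–H. Only about one equivalent of amine is present, because the hydroxyl proton is taken by n-BuLi.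
  - Surplus base at higher temperature may open ring B by elimination through C3–H, or lithiate next to chlorine.
  - If the silyl group shifts to the secondary alkoxide, the primary oxygen is offered to the aryne instead.
- Fallback: the proton quench is accepted and the oxygen is installed separately. From 10, lithium 2,2,6,6-tetramethylpiperidide (2.2 equiv, THF, −78 → −20 °C) followed by methanol should give (2S,3R)-5-chloro-2-(3,4-dimethoxyphenyl)-3-[(triisopropylsilyloxy)methyl]-2,3-dihydrobenzofuran F1 by the classical alkoxide–aryne cyclization. Sterically governed C–H borylation with [Ir(OMe)(cod)]2, 4,4′-di-tert-butyl-2,2′-bipyridine and B2pin2 should then give (2S,3R)-5-chloro-2-(3,4-dimethoxyphenyl)-7-(4,4,5,5-tetramethyl-1,3,2-dioxaborolan-2-yl)-3-[(triisopropylsilyloxy)methyl]-2,3-dihydrobenzofuran F2. C7 is the expected site: it is flanked only by the tied-back ring oxygen, whereas C4 lies between two substituents, C6 is next to chlorine, and each C–H of ring C is next to a methoxy group or the branched C2 carbon. Oxidation with NaBO3·4H2O in THF/H2O returns to the route at 15.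

**Step 2.**
- What may go wrong: addition to the electron-rich aldehyde may be sluggish, and the α-aryl aldolate 7 may undergo retro-aldol equilibration, which lowers conversion and erodes the syn selectivity.
- Fallback: a chlorotitanium enolate of a thiazolidinethione imide, which is more Lewis acidic towards the aldehyde and whose adducts are cleaved very easily. From 1, acylation of commercial (S)-4-benzylthiazolidine-2-thione (N,N′-dicyclohexylcarbodiimide, DMAP, CH2Cl2) gives (S)-4-benzyl-3-[2-(5-chloro-2-fluorophenyl)acetyl]thiazolidine-2-thione F3. TiCl4, i-Pr2NEt and N-methylpyrrolidinone in CH2Cl2, then 5, should give the syn adduct of the same sense, (2S,3S)-1-[(S)-4-benzyl-2-thioxothiazolidin-3-yl]-2-(5-chloro-2-fluorophenyl)-3-(3,4-dimethoxyphenyl)-3-hydroxypropan-1-one F4. LiBH4 in THF reduces F4 to diol 9, where the route is rejoined.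

**Step 3.**
- What may go wrong: retro-aldol fragmentation of the β-alkoxide, or epimerization at the acidic α-aryl carbon, may compete with hydride delivery to the imide.
- Fallback: the hydroxyl is masked before reduction. From 8, Et3SiOTf and 2,6-lutidine give (S)-4-benzyl-3-[(2S,3S)-2-(5-chloro-2-fluorophenyl)-3-(3,4-dimethoxyphenyl)-3-(triethylsilyloxy)propanoyl]oxazolidin-2-one F5. LiBH4 gives (2R,3S)-2-(5-chloro-2-fluorophenyl)-3-(3,4-dimethoxyphenyl)-3-(triethylsilyloxy)propan-1-ol F6. TIPSCl and imidazole give (1S,2R)-2-(5-chloro-2-fluorophenyl)-1-(3,4-dimethoxyphenyl)-1-(triethylsilyloxy)-3-(triisopropylsilyloxy)propane F7. Buffered HF·pyridine in THF at 0 °C removes only the triethylsilyl ether and returns to the route at 10.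

**Step 7.**
- What may go wrong: oxidative addition into the electron-rich C5–Cl bond may be slow, so that protodeboronation and decomposition of alkenyl boronate 17 win.
- Fallback: a Heck reaction, which needs no boron partner and tolerates long heating, followed by reduction. From 16, methyl acrylate with Pd2(dba)3, P(t-Bu)3 and Cy2NMe in dioxane at 100 °C gives methyl (E)-3-[(2S,3R)-2-(3,4-dimethoxyphenyl)-7-methoxy-3-[(triisopropylsilyloxy)methyl]-2,3-dihydrobenzofuran-5-yl]prop-2-enoate F8. Diisobutylaluminium hydride in CH2Cl2 at −78 °C gives (E)-3-[(2S,3R)-2-(3,4-dimethoxyphenyl)-7-methoxy-3-[(triisopropylsilyloxy)methyl]-2,3-dihydrobenzofuran-5-yl]prop-2-en-1-ol F9. Bu4NF in THF then gives 19 directly.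

## Further compounds

F1 | step 5 | (2S,3R)-5-chloro-2-(3,4-dimethoxyphenyl)-3-[(triisopropylsilyloxy)methyl]-2,3-dihydrobenzofuran | COc1ccc([C@H]2Oc3ccc(Cl)cc3[C@@H]2CO[Si](C(C)C)(C(C)C)C(C)C)cc1OC
F2 | step 5 | (2S,3R)-5-chloro-2-(3,4-dimethoxyphenyl)-7-(4,4,5,5-tetramethyl-1,3,2-dioxaborolan-2-yl)-3-[(triisopropylsilyloxy)methyl]-2,3-dihydrobenzofuran | COc1ccc([C@H]2Oc3c(B4OC(C)(C)C(C)(C)O4)cc(Cl)cc3[C@@H]2CO[Si](C(C)C)(C(C)C)C(C)C)cc1OC
F3 | step 2 | (S)-4-benzyl-3-[2-(5-chloro-2-fluorophenyl)acetyl]thiazolidine-2-thione | O=C(Cc1cc(Cl)ccc1F)N1[C@@H](Cc2ccccc2)CSC1=S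
F4 | step 2 | (2S,3S)-1-[(S)-4-benzyl-2-thioxothiazolidin-3-yl]-2-(5-chloro-2-fluorophenyl)-3-(3,4-dimethoxyphenyl)-3-hydroxypropan-1-one | COc1ccc([C@@H](O)[C@@H](C(=O)N3[C@@H](Cc4ccccc4)CSC3=S)c2cc(Cl)ccc2F)cc1OC
F5 | step 3 | (S)-4-benzyl-3-[(2S,3S)-2-(5-chloro-2-fluorophenyl)-3-(3,4-dimethoxyphenyl)-3-(triethylsilyloxy)propanoyl]oxazolidin-2-one | COc1ccc([C@@H](O[Si](CC)(CC)CC)[C@@H](C(=O)N3[C@@H](Cc4ccccc4)COC3=O)c2cc(Cl)ccc2F)cc1OC
F6 | step 3 | (2R,3S)-2-(5-chloro-2-fluorophenyl)-3-(3,4-dimethoxyphenyl)-3-(triethylsilyloxy)propan-1-ol | COc1ccc([C@@H](O[Si](CC)(CC)CC)[C@@H](CO)c2cc(Cl)ccc2F)cc1OC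
F7 | step 3 | (1S,2R)-2-(5-chloro-2-fluorophenyl)-1-(3,4-dimethoxyphenyl)-1-(triethylsilyloxy)-3-(triisopropylsilyloxy)propane | COc1ccc([C@@H](O[Si](CC)(CC)CC)[C@@H](CO[Si](C(C)C)(C(C)C)C(C)C)c2cc(Cl)ccc2F)cc1OC
F8 | step 7 | methyl (E)-3-[(2S,3R)-2-(3,4-dimethoxyphenyl)-7-methoxy-3-[(triisopropylsilyloxy)methyl]-2,3-dihydrobenzofuran-5-yl]prop-2-enoate | COc1ccc([C@H]2Oc3c(OC)cc(/C=C/C(=O)OC)cc3[C@@H]2CO[Si](C(C)C)(C(C)C)C(C)C)cc1OC
F9 | step 7 | (E)-3-[(2S,3R)-2-(3,4-dimethoxyphenyl)-7-methoxy-3-[(triisopropylsilyloxy)methyl]-2,3-dihydrobenzofuran-5-yl]prop-2-en-1-ol | COc1ccc([C@H]2Oc3c(OC)cc(/C=C/CO)cc3[C@@H]2CO[Si](C(C)C)(C(C)C)C(C)C)cc1OC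
A1 | alternative 1 | (2S,3R)-5-bromo-3-(tert-butyldimethylsilyloxymethyl)-2-(3,4-dimethoxyphenyl)-7-methoxy-2,3-dihydrobenzofuran | COc1ccc([C@H]2Oc3c(OC)cc(Br)cc3[C@@H]2CO[Si](C)(C)C(C)(C)C)cc1OC
A2 | alternative 1 | 4-bromo-2-[2-(tert-butyldimethylsilyloxy)-1-(4-methylphenylsulfonyl)ethyl]-6-methoxyphenol (racemic) | COc1cc(Br)cc(C(CO[Si](C)(C)C(C)(C)C)S(=O)(=O)c2ccc(C)cc2)c1O
A3 | alternative 1 | trans-1-(3,4-dimethoxybenzyl)-2,5-dimethylthiolan-1-ium tetrafluoroborate (one antipode; configuration not encoded in the SMILES) | COc1ccc(C[S+]2C(C)CCC2C)cc1OC.F[B-](F)(F)F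
A4 | alternative 2 | methyl (2S,3S)-5-bromo-2-(3,4-dimethoxyphenyl)-7-methoxy-2,3-dihydrobenzofuran-3-carboxylate (trans) | COc1ccc([C@H]2Oc3c(OC)cc(Br)cc3[C@@H]2C(=O)OC)cc1OC
A5 | alternative 2 | (S)-6-bromo-2-(3,4-dimethoxyphenyl)-8-methoxychroman-4-one | COc1ccc([C@@H]2CC(=O)c3cc(Br)cc(OC)c3O2)cc1OC
A6 | alternative 2 | (E)-1-(5-bromo-2-hydroxy-3-methoxyphenyl)-3-(3,4-dimethoxyphenyl)prop-2-en-1-one | COc1ccc(/C=C/C(=O)c2cc(Br)cc(OC)c2O)cc1OC
A7 | alternative 3 | (2S,3R)-2-(3,4-dimethoxyphenyl)-3-(hydroxymethyl)-7-methoxy-2,3-dihydrobenzofuran-5-carbaldehyde | COc1ccc([C@H]2Oc3c(OC)cc(C=O)cc3[C@@H]2CO)cc1OC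
A8 | alternative 3 | (E)-3-[2-(3,4-dimethoxyphenyl)ethenyl]-4-hydroxy-5-methoxybenzaldehyde | COc1ccc(/C=C/c2cc(C=O)cc(OC)c2O)cc1OC
A9 | alternative 3 | formaldehyde | C=O
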